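The bicycle is cut at C5–C6 (3,7-dioxabicyclo[3.3.0]octane numbering, guaiacyl on C2, prenyloxyaryl on C6). The feature exploited is that C6 is benzylic, α to O7 and δ to C5, with O7 itself filling the γ position of the C5–C1–C8–O7–C6 chain. A photoexcited C5 ketone in ring A therefore takes a C6 hydrogen, and the 1,5-biradical collapses. One irradiation forms C5–C6, closes ring B and sets C5 and C6. The precursor is the trans-(4S,5R)-5-aryl-4-[(arylmethoxy)methyl]oxolan-3-one 14, built from (S)-3-hydroxy-γ-butyrolactone and unmasked last by a neutral oxidation. The surplus C5 hydroxyl is then removed by radical reduction.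

Key step: step 9

Remark on labels: C1–C8/O3/O7 denote the same atoms in every intermediate (C2 = guaiacyl-bearing carbon, C1/C5 = later bridgeheads, C4 and C8 = the two OCH2 carbons, C6 = prenyloxyaryl-bearing carbon).
Remark on configuration: the target is (1S,2R,5S,6R), the (−)-pinoresinol series, cis-fused with both aryl groups exo. The descriptors of 16 and 17 read (1S,2R,5R,6S) only because the CIP priorities change.
Remark on C2 in 5 and 6: the carbinol is assumed to form as an epimer mixture. This is harmless, because step 4 passes through the planar benzylic cation.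
Remark on design: no enolate is ever placed β to the benzylic C2–O3 bond, since retro-oxa-Michael opening would racemise C2. The ketone, whose C1–H is flanked by two β C–O bonds, appears only one step before the irradiation. The phenol stays silylated because a free phenol would quench the excited carbonyl.

Step 1
Reactants: 1 vanillin
Product: 2 4-(tert-butyldimethylsilyloxy)-3-methoxybenzaldehyde
Conditions: TBSCl, imidazole, DMF, rt
Reagents that add atoms: tert-butyldimethylsilyl chloride, CC(C)(C)[Si](C)(C)Cl
Why: Imidazole-promoted silylation of a phenol, which masks the acidic OH through the enolate, tin, photochemical and radical steps.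

Step 2
Reactants: 3 (S)-3-hydroxy-γ-butyrolactone; 2 4-(tert-butyldimethylsilyloxy)-3-methoxybenzaldehyde
Product: 5 (3S,4S)-3-{[4-(tert-butyldimethylsilyloxy)-3-methoxyphenyl](hydroxy)methyl}-4-hydroxyoxolan-2-one (3,4-trans; both carbinol epimers), via dilithio dianion 4 (not isolated)
Conditions: 3, LiN(iPr)2 (2.2 equiv), THF, −78 °C; then 2, −78 °C; AcOH quench at −78 °C
Reagents that add atoms: lithium diisopropylamide, CC(C)N([Li])C(C)C (lithium, held in 4 only)
Why: In this Fráter–Seebach-type dianion aldol addition the lithium alkoxide on C5 suppresses β-elimination and shields one ring face, so the aldehyde should add to C1 trans to it and C1 is set from the chiral pool.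

Step 3
Reactants: 5 aldol adduct
Product: 6 (2S,3S)-1-[4-(tert-butyldimethylsilyloxy)-3-methoxyphenyl]-2-(hydroxymethyl)butane-1,3,4-triol (both C1 carbinol epimers)
Conditions: LiBH4, THF, 0 °C to rt; aq. NH4Cl
Reagents that add atoms: none
Why: Hydride reduction of a lactone to the 1,4-diol frees the C4 and C8 hydroxyls, touches no stereocentre and leaves the aryl silyl ether intact.

Step 4
Reactants: 6 tetraol
Product: 7 (3S,4R,5R)-5-[4-(tert-butyldimethylsilyloxy)-3-methoxyphenyl]-4-(hydroxymethyl)oxolan-3-ol (aryl trans to CH2OH, CH2OH cis to OH)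
Conditions: CSA (0.1 equiv), CH2Cl2–MeCN, rt
Reagents that add atoms: none
Why: In this acid-catalysed SN1 cycloetherification through the p-silyloxybenzyl cation only the C4 hydroxyl can close a five-membered ring (the C5 and C8 hydroxyls would give oxetanes), and reversible ionisation should deliver the isomer with the aryl group anti to the C1 and C5 substituents, which sets C2 as R.

Step 5
Reactants: 8 vanillyl alcohol; 9 prenyl bromide
Product: 10 [3-methoxy-4-(3-methylbut-2-enyloxy)phenyl]methanol
Conditions: K2CO3, acetone, reflux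
Reagents that add atoms: none
Why: This Williamson ether synthesis is selective because K2CO3 deprotonates only the phenol and not the benzylic alcohol.

Step 6
Reactants: 10 O-prenylvanillyl alcohol
Product: 11 4-(bromomethyl)-2-methoxy-1-(3-methylbut-2-enyloxy)benzene (used at once)
Conditions: CBr4, PPh3, CH2Cl2, 0 °C
Reagents that add atoms: carbon tetrabromide, BrC(Br)(Br)Br
Why: The Appel reaction runs under neutral conditions, which avoids HBr addition to the prenyl alkene and cleavage of the prenyl ether.

Step 7
Reactants: 7 ring-A diol; 11 benzylic bromide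
Product: 13 (3S,4R,5R)-5-[4-(tert-butyldimethylsilyloxy)-3-methoxyphenyl]-4-({[3-methoxy-4-(3-methylbut-2-enyloxy)phenyl]methoxy}methyl)oxolan-3-ol, via dibutylstannylene acetal 12 (not isolated)
Conditions: Bu2SnO, toluene, reflux (−H2O); then 11, Bu4NBr, toluene, 70 °C
Reagents that add atoms: dibutyltin oxide, CCCC[Sn](=O)CCCC (tin and butyl groups, held in 12 only)
Why: In this stannylene-acetal-directed monoalkylation the cis-1,3-diol forms a six-membered tin acetal whose primary oxygen is alkylated preferentially under bromide activation, and no strong base is present to attack the aryl silyl ether.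

Step 8
Reactants: 13 ether alcohol
Product: 14 (4S,5R)-5-[4-(tert-butyldimethylsilyloxy)-3-methoxyphenyl]-4-({[3-methoxy-4-(3-methylbut-2-enyloxy)phenyl]methoxy}methyl)oxolan-3-one (4,5-trans)
Conditions: Dess–Martin periodinane, NaHCO3, CH2Cl2, 0 °C to rt
Reagents that add atoms: none
Why: The buffered Dess–Martin oxidation is essentially neutral, so C1 should not enolise, neither β C–O bond (C8–O7, C2–O3) should be eliminated, and the alkene and aryl ethers are inert.

Step 9
Reactants: 14 ring-A ketone
Product: 16 (1S,2R,5R,6S)-2-[4-(tert-butyldimethylsilyloxy)-3-methoxyphenyl]-6-[3-methoxy-4-(3-methylbut-2-enyloxy)phenyl]-3,7-dioxabicyclo[3.3.0]octan-5-ol (cis-fused; both aryl groups exo), via 1,5-biradical 15 (not isolated)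
Conditions: hν (medium-pressure Hg lamp, Pyrex filter, λ > 300 nm), degassed benzene (ca. 3 mM), 15–20 °C
Reagents that add atoms: none
Why: n→π* excitation of the C5 carbonyl is followed by a 1,6-hydrogen transfer from C6 (directly through a seven-membered transition state, or stepwise by electron transfer from the dialkoxyarene and then proton transfer) to give biradical 15, whose two radical centres combine to form C5–C6. The closest known reaction type is the Norrish–Yang-type δ-hydrogen abstraction and cyclisation of β-alkoxy ketones to oxolan-3-ols, which is established for 4-(benzyloxymethyl)oxolan-3-ones giving bridgehead-hydroxylated furofurans. Ring B (C5–C6–O7–C8–C1) closes as a five-membered ring by 1,5-radical–radical recombination. C5 is controlled by the tether, because C8 sits on one face of ring A, C6 can reach the C5 radical only from that face, and the hydroxyl therefore ends cis to H1 in the only accessible (cis) ring fusion. C6 is controlled by sterics in the closing biradical, where the planar benzylic radical should turn its aryl group to the convex face, away from C4 and ring A. The chemoselectivity needed rests on O7 occupying the γ position (no Norrish type 2 cleavage), on the weak, doubly activated C6–H bond, on light that only the ketone absorbs (which also leaves the carbonyl-free product untouched), and on high dilution, which disfavours bimolecular oxetane formation with the prenyl alkene.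

Step 10
Reactants: 16 bridgehead alcohol
Product: 17 methyl oxalate of 16 at the C5 oxygen, (1S,2R,5R,6S)
Conditions: ClC(O)CO2Me, Et3N, DMAP (cat.), CH2Cl2, 0 °C to rt
Reagents that add atoms: methyl chlorooxoacetate, COC(=O)C(=O)Cl
Why: In this DMAP-catalysed acylation the small, very electrophilic acid chloride should reach the hindered tertiary hydroxyl without acid or heat.

Step 11
Reactants: 17 methyl oxalate
Product: 18 (1S,2R,5S,6R)-2-[4-(tert-butyldimethylsilyloxy)-3-methoxyphenyl]-6-[3-methoxy-4-(3-methylbut-2-enyloxy)phenyl]-3,7-dioxabicyclo[3.3.0]octane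
Conditions: Bu3SnH (excess, ≥0.2 M), AIBN (cat.), toluene, reflux
Reagents that add atoms: none
Why: In this Barton–McCombie-type radical deoxygenation of a tertiary alcohol through its methyl oxalate, stannyl radical addition releases the C5 radical, which takes hydrogen on the convex face because only the cis-fused bicycle is accessible, so C5 is set as S while the trisubstituted alkene stays inert.

Step 12
Reactants: 18 silyl ether
Product: 19 target, 4-{(1S,2R,5S,6R)-6-[3-methoxy-4-(3-methylbut-2-enyloxy)phenyl]-3,7-dioxabicyclo[3.3.0]octan-2-yl}-2-methoxyphenol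
Conditions: Bu4NF, AcOH (1:1), THF, 0 °C
Reagents that add atoms: none
Why: Fluoride cleaves the aryl silyl ether, the acetic acid buffer protonates the phenoxide at once, and the prenyl ether and the benzylic ethers are untouched.

Compound list
1 | vanillin | COc1cc(C=O)ccc1O | starting material
2 | 4-(tert-butyldimethylsilyloxy)-3-methoxybenzaldehyde | COc1cc(C=O)ccc1O[Si](C)(C)C(C)(C)C | intermediate
3 | (S)-3-hydroxy-γ-butyrolactone | O=C1C[C@H](O)CO1 | starting material
4 | dilithio dianion of 3 (lithium enolate and lithium alkoxide) | [Li]OC1=C[C@H](O[Li])CO1 | intermediate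
5 | (3S,4S)-aldol adduct, carbinol epimers | COc1cc(ccc1O[Si](C)(C)C(C)(C)C)C(O)[C@H]1[C@H](O)COC1=O | intermediate
6 | (2S,3S)-tetraol, carbinol epimers | COc1cc(ccc1O[Si](C)(C)C(C)(C)C)C(O)[C@H](CO)[C@H](O)CO | intermediate
7 | (3S,4R,5R)-5-aryl-4-(hydroxymethyl)oxolan-3-ol | COc1cc(ccc1O[Si](C)(C)C(C)(C)C)[C@@H]1OC[C@@H](O)[C@H]1CO | intermediate
8 | vanillyl alcohol | COc1cc(CO)ccc1O | starting material
9 | prenyl bromide | CC(C)=CCBr | starting material
10 | [3-methoxy-4-(3-methylbut-2-enyloxy)phenyl]methanol | COc1cc(CO)ccc1OCC=C(C)C | intermediate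
11 | 4-(bromomethyl)-2-methoxy-1-(3-methylbut-2-enyloxy)benzene | COc1cc(CBr)ccc1OCC=C(C)C | intermediate
12 | dibutylstannylene acetal of 7 | COc1cc(ccc1O[Si](C)(C)C(C)(C)C)[C@@H]1OC[C@H]2O[Sn](CCCC)(CCCC)OC[C@@H]12 | intermediate
13 | (3S,4R,5R)-ether alcohol | COc1cc(ccc1O[Si](C)(C)C(C)(C)C)[C@@H]1OC[C@@H](O)[C@H]1COCc1ccc(OCC=C(C)C)c(OC)c1 | intermediate
14 | (4S,5R)-ring-A ketone, precursor of the key step | COc1cc(ccc1O[Si](C)(C)C(C)(C)C)[C@@H]1OCC(=O)[C@H]1COCc1ccc(OCC=C(C)C)c(OC)c1 | intermediate
15 | 1,5-biradical (C5 ketyl, C6 benzylic α-oxy radical) | COc1cc(ccc1O[Si](C)(C)C(C)(C)C)[C@@H]1OC[C](O)[C@H]1CO[CH]c1ccc(OCC=C(C)C)c(OC)c1 | intermediate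
16 | (1S,2R,5R,6S)-C5-hydroxy furofuran, product of the key step | COc1cc([C@@H]2OC[C@]3(O)[C@H]2CO[C@H]3c2ccc(OCC=C(C)C)c(OC)c2)ccc1O[Si](C)(C)C(C)(C)C | intermediate
17 | C5 methyl oxalate of 16 | COc1cc([C@@H]2OC[C@]3(OC(=O)C(=O)OC)[C@H]2CO[C@H]3c2ccc(OCC=C(C)C)c(OC)c2)ccc1O[Si](C)(C)C(C)(C)C | intermediate
18 | (1S,2R,5S,6R)-O-silyl ether of the target | COc1cc([C@@H]2OC[C@@H]3[C@H]2CO[C@H]3c2ccc(OCC=C(C)C)c(OC)c2)ccc1O[Si](C)(C)C(C)(C)C | intermediate
19 | CNP0185952.2, mono-O-prenyl (−)-pinoresinol | COc1cc([C@@H]2OC[C@@H]3[C@H]2CO[C@H]3c2ccc(OCC=C(C)C)c(OC)c2)ccc1O | target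

Total step count: 12. Longest linear sequence: 10 (steps 1–4 and 7–12, from vanillin).

Steps most likely to fail

Step 9. Several processes could compete with the cyclisation:
- α-cleavage of the excited oxolanone with loss of CO;
- reverse hydrogen transfer in the biradical;
- interception of the excited carbonyl by the prenyl alkene;
- closure with the aryl group turned to the concave face.

The fallback makes C5–C6 by a polar addition and closes ring B at C6–O7. It sets out from 7 and comes back at 18, bypassing steps 7–11.
- The primary hydroxyl of 7 is tritylated (TrCl, pyridine, DMAP) to trityl ether F1.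
- Dess–Martin oxidation gives ketone F2.
- Non-basic Petasis methylenation (Cp2TiMe2, toluene, 70 °C) gives exocyclic alkene F3.
- Hydroboration with 9-BBN on the face anti to the C1 trityloxymethyl group, then NaBO3, should give hydroxymethyl compound F4 with C6 cis to C8.
- Dess–Martin oxidation gives aldehyde F5, which is used at once.
- Aryl bromide F6 is made from commercial 4-bromo-2-methoxyphenol, 9 and K2CO3, and is converted with Mg in THF into Grignard reagent F7.
- F7 is added to F5 at −78 °C to give carbinol F8 (C6 epimers).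
- CSA in moist CH2Cl2 removes the trityl group and ionises C6. The C8 hydroxyl then captures the cation on the cis template with the aryl group exo, giving 18.

Step 2. The aldol addition could suffer from incomplete double deprotonation, β-elimination of the C5 alkoxide, retro-aldol cleavage during the quench, or erosion of facial selectivity at C1.

The fallback uses auxiliary control in place of chiral-pool control. It sets out from 2 and comes back at 14.
- Commercial (R)-4-benzyl-2-oxazolidinone is acylated with (E)-crotonyl chloride (n-BuLi, THF, −78 °C) to N-crotonyl imide F9.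
- A deconjugative Evans syn-aldol addition to 2 (Bu2BOTf, Et3N, CH2Cl2, −78 °C) gives α-vinyl aldol adduct F10, in which the auxiliary sets C1.
- LiBH4 releases the auxiliary and gives ene-diol F11.
- OsO4 (cat.) with NMO gives tetraol F12 (C5 epimers).
- CSA closure as in step 4 gives diol F13.
- Stannylene alkylation with 11 as in step 7 gives ether alcohol F14.
- Dess–Martin oxidation as in step 8 erases C5 and converges on 14.

Step 11. The alcohol could be returned by attack at the oxalate carbonyl instead of C–O scission. The C5 radical could also open ring A by β-scission of C1–C2 before hydrogen transfer.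

The fallback is a tin-free decarboxylative chain with a faster hydrogen donor. It sets out from 16 and comes back at 18.
- 16 is treated with oxalyl chloride (2,6-di-tert-butylpyridine, benzene, rt, then evaporation) to give chlorooxalate F15.
- F15 is added to NaC5H4NOS (the sodium salt of N-hydroxypyridine-2-thione) and tert-butyl thiol in refluxing benzene.
- Mixed oxalate thiohydroxamate F16 forms and fragments in a Barton-ester chain with loss of two CO2.
- The C5 radical takes hydrogen from the thiol on the convex face, giving 18.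

Further compounds
F1 | step 9 | 8-O-trityl ether of 7 | COc1cc(ccc1O[Si](C)(C)C(C)(C)C)[C@@H]1OC[C@@H](O)[C@H]1COC(c1ccccc1)(c1ccccc1)c1ccccc1
F2 | step 9 | C5 ketone of F1 | COc1cc(ccc1O[Si](C)(C)C(C)(C)C)[C@@H]1OCC(=O)[C@H]1COC(c1ccccc1)(c1ccccc1)c1ccccc1
F3 | step 9 | C5 exocyclic methylene compound | COc1cc(ccc1O[Si](C)(C)C(C)(C)C)[C@@H]1OCC(=C)[C@H]1COC(c1ccccc1)(c1ccccc1)c1ccccc1
F4 | step 9 | C5 hydroxymethyl compound, C6 cis to C8 | COc1cc(ccc1O[Si](C)(C)C(C)(C)C)[C@@H]1OC[C@@H](CO)[C@H]1COC(c1ccccc1)(c1ccccc1)c1ccccc1
F5 | step 9 | C6 aldehyde | COc1cc(ccc1O[Si](C)(C)C(C)(C)C)[C@@H]1OC[C@@H](C=O)[C@H]1COC(c1ccccc1)(c1ccccc1)c1ccccc1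
F6 | step 9 | 4-bromo-2-methoxy-1-(3-methylbut-2-enyloxy)benzene | COc1cc(Br)ccc1OCC=C(C)C
F7 | step 9 | [3-methoxy-4-(3-methylbut-2-enyloxy)phenyl]magnesium bromide | COc1cc([Mg]Br)ccc1OCC=C(C)C
F8 | step 9 | C6 carbinol, epimers at C6 | COc1cc(ccc1O[Si](C)(C)C(C)(C)C)[C@@H]1OC[C@@H](C(O)c2ccc(OCC=C(C)C)c(OC)c2)[C@H]1COC(c1ccccc1)(c1ccccc1)c1ccccc1
F9 | step 2 | (R)-4-benzyl-3-[(E)-but-2-enoyl]oxazolidin-2-one | C/C=C/C(=O)N1[C@H](Cc2ccccc2)COC1=O
F10 | step 2 | (2R,3R)-syn α-vinyl aldol imide | C=C[C@H]([C@@H](O)c1ccc(O[Si](C)(C)C(C)(C)C)c(OC)c1)C(=O)N1[C@H](Cc2ccccc2)COC1=O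
F11 | step 2 | 1-aryl-2-vinylpropane-1,3-diol | C=C[C@@H](CO)[C@@H](O)c1ccc(O[Si](C)(C)C(C)(C)C)c(OC)c1
F12 | step 2 | tetraol, epimers at C5 | OCC(O)[C@@H](CO)[C@@H](O)c1ccc(O[Si](C)(C)C(C)(C)C)c(OC)c1
F13 | step 2 | ring-A diol, epimers at C5 | COc1cc(ccc1O[Si](C)(C)C(C)(C)C)[C@@H]1OCC(O)[C@H]1CO
F14 | step 2 | ether alcohol, epimers at C5 | COc1cc(ccc1O[Si](C)(C)C(C)(C)C)[C@@H]1OCC(O)[C@H]1COCc1ccc(OCC=C(C)C)c(OC)c1
F15 | step 11 | C5 chlorooxalate of 16 | COc1cc([C@@H]2OC[C@]3(OC(=O)C(=O)Cl)[C@H]2CO[C@H]3c2ccc(OCC=C(C)C)c(OC)c2)ccc1O[Si](C)(C)C(C)(C)C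
F16 | step 11 | mixed oxalate of 16 and N-hydroxypyridine-2-thione | COc1cc([C@@H]2OC[C@]3(OC(=O)C(=O)On4ccccc4=S)[C@H]2CO[C@H]3c2ccc(OCC=C(C)C)c(OC)c2)ccc1O[Si](C)(C)C(C)(C)C
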